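**Plan**

- The target is epigallocatechin-(4β→8)-epigallocatechin 3-O-gallate-(4β→8)-epigallocatechin. The retrosynthesis removes the benzyl groups, cuts the C2–aryl (ring B) and C3–O bonds of the top unit (back to a C2=C3 enol ether), then C4–C4a and O1–C2 of top ring C, then the C8–alkenyl bond on the middle ring A, then the interflavan bond C4(middle)–C8(bottom), and last the gallate ester.
- The enabling feature: ring A of the top unit carries H at both C6 and C8, and its C4 is bonded to C8 of the middle ring A. Top ring C (C4–C4a and O1–C2) can therefore be built from a symmetric 3,5-dioxygenated phenol and a propenal placed on C8 of the middle unit.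
- Forward: one penta-O-benzyl ether of (−)-epigallocatechin serves both lower units. It is galloylated, brominated at C8 and activated at C4 (middle unit), or O-benzylated at C3 (bottom unit), and the two are joined. The C8 bromide becomes the enal, top rings A and C are annulated onto it, and the lactol is dehydrated, epoxidised and arylated at C2 (ring B). Hydrogenolysis finishes.
- Stereochemistry: C2 and C3 of the middle and bottom units come from the natural flavanol. Middle C4 arises by trans addition to the flavan-4-yl cation. Top C4 is set by the (S)-prolinol silyl ether catalyst. Top C3 and C2 are relayed from C4 (epoxidation anti to the C4 aryl, then aryl delivery syn to the epoxide oxygen).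

Key step: step 8

Assumption: both interflavan bonds are read from the given structure as 4β→8 (3,4-trans) with every flavan unit 2,3-cis (2R,3R in the parent flavanols). 3,4,5-Tris(benzyloxy)benzoic acid, 3,5-bis(benzyloxy)phenol and the pinacol alkenylboronate are taken as purchased compounds.

**Step 1**
Reactants: 1 (−)-epigallocatechin
Product: 2 5,7,3',4',5'-penta-O-benzyl-epigallocatechin (free 3-OH)
Conditions: BnBr (5.5 equiv), K2CO3, DMF, 0 °C → rt, argon
Reagents that add atoms: benzyl bromide, BrCc1ccccc1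
Why: Williamson benzylation with a carbonate base should alkylate the five phenols only, the secondary C3 hydroxyl being too weakly acidic, and C2 is not expected to epimerise once the phenols are capped.

**Step 2**
Reactants: 2 penta-O-benzyl-epigallocatechin; 3 3,4,5-tris(benzyloxy)benzoic acid
Product: 4 octa-O-benzyl-epigallocatechin gallate [(2R,3R)-5,7-bis(benzyloxy)-2-[3,4,5-tris(benzyloxy)phenyl]chroman-3-yl 3,4,5-tris(benzyloxy)benzoate]
Conditions: DCC, DMAP, CH2Cl2, 0 °C → rt
Reagents that add atoms: none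
Why: Steglich esterification acylates the axial C3 hydroxyl through the DMAP acylpyridinium ion under neutral conditions, so neither stereocentre is touched.

**Step 3**
Reactants: 4 octa-O-benzyl-epigallocatechin gallate
Product: 5 8-bromo-octa-O-benzyl-epigallocatechin gallate
Conditions: NBS (1.0 equiv), CH2Cl2, −78 °C → 0 °C
Reagents that add atoms: N-bromosuccinimide, O=C1CCC(=O)N1Br
Why: Electrophilic aromatic bromination of a 5,7-dibenzyloxyflavan is expected at C8, the most nucleophilic ring A position; the bromine caps C8 against self-condensation in step 6 and is the cross-coupling handle of step 7.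

**Step 4**
Reactants: 5 8-bromo-octa-O-benzyl-epigallocatechin gallate
Product: 6 8-bromo-4β-(2-ethoxyethoxy)-octa-O-benzyl-epigallocatechin gallate (3,4-trans)
Conditions: DDQ (2 equiv), 2-ethoxyethanol (5 equiv), CH2Cl2, rt
Reagents that add atoms: 2-ethoxyethanol, CCOCCO
Why: DDQ benzylic oxidation abstracts hydride from C4, which is activated by the ring A oxygens, and the alcohol should trap the cation trans to the C3 gallate (4β); this configuration is lost again in step 6.

**Step 5**
Reactants: 2 penta-O-benzyl-epigallocatechin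
Product: 7 3,5,7,3',4',5'-hexa-O-benzyl-epigallocatechin
Conditions: NaH, BnBr, DMF, 0 °C → rt
Reagents that add atoms: benzyl bromide, BrCc1ccccc1
Why: Williamson etherification of the C3 alkoxide removes the last free hydroxyl of the bottom unit, so that the later sulfonylation, dioxirane and organoaluminium steps meet no OH there.

**Step 6**
Reactants: 6 8-bromo-4β-(2-ethoxyethoxy)-octa-O-benzyl-epigallocatechin gallate; 7 hexa-O-benzyl-epigallocatechin (2 equiv)
Product: 8 dimer bromide: 8-bromo-octa-O-benzyl-epigallocatechin gallate-(4β→8)-hexa-O-benzyl-epigallocatechin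
Conditions: TMSOTf (0.5 equiv), CH2Cl2, −78 °C; aq. NaHCO3
Reagents that add atoms: none
Why: Lewis acid ionisation of the C4 ether gives the flavan-4-yl cation, which C8 of 7 attacks in a Friedel–Crafts alkylation from the face opposite the C3 gallate (with possible acyloxonium participation) and the C2 aryl group, setting middle C4 as 4β (3,4-trans), while the 8-bromo cap prevents self-oligomerisation.

**Step 7**
Reactants: 8 dimer bromide; 9 (E)-2-(3,3-diethoxyprop-1-enyl)-4,4,5,5-tetramethyl-1,3,2-dioxaborolane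
Product: 11 dimer enal bearing an (E)-3-oxoprop-1-enyl group at C8 of the middle unit, via diethyl acetal 10 (not isolated)
Conditions: Pd(OAc)2 (5 mol %), SPhos (10 mol %), K3PO4, toluene–H2O, 80 °C; then PPTS, acetone–H2O, rt
Reagents that add atoms: water, O
Why: Suzuki–Miyaura coupling with a dialkylbiarylphosphine ligand suited to di-ortho-oxygenated, electron-rich aryl bromides should transfer the alkenyl group with retention of E geometry, and mild acid hydrolysis of the allylic acetal then unmasks the enal without touching the benzyl ethers, the ester or the interflavan bond.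

**Step 8**
Reactants: 11 dimer enal; 12 3,5-bis(benzyloxy)phenol (1.5 equiv)
Product: 13 dimer carrying at C8 of the middle unit a (4R)-5,7-bis(benzyloxy)chroman-2-ol bonded through its C4 (both C2 anomers)
Conditions: (S)-2-[diphenyl(trimethylsilyloxy)methyl]pyrrolidine (20 mol %), PhCO2H (20 mol %), toluene, 0 °C → rt
Reagents that add atoms: none
Why: The secondary amine condenses with the enal to an E-configured, s-trans iminium ion whose β-carbon is attacked by the phenol carbon ortho to the hydroxyl and para to a benzyloxy group (Friedel–Crafts conjugate addition, forming C4–C4a), after which rearomatisation and hydrolysis of the enamine release the aldehyde and the catalyst. The closest known reaction type is the diarylprolinol silyl ether-catalysed Friedel–Crafts alkylation and hemiacetalisation of electron-rich phenols and naphthols with β-aryl enals to 4-arylchroman-2-ols. Ring C of the top unit then closes by 6-exo-trig addition of the phenol oxygen to the aldehyde carbon (O1–C2), giving the lactol as both anomers, which does not matter because C2 becomes trigonal in step 9. The new C4 stereocentre is under catalyst control: the CPh2(OSiMe3) group of the (S)-amine covers the Re face of the β-carbon, so the arene should add to the Si face, which corresponds to 4R, the 4β series of the target. The step needs the catalyst to override the distant stereocentres of the dimer (the nearest, C2 of the middle unit, lies four bonds from the β-carbon) and needs ortho rather than para C-alkylation; the two ortho positions of the symmetric phenol are equivalent and less hindered than the position between the two benzyloxy groups, and only the ortho adduct is drawn forward by lactol formation.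

**Step 9**
Reactants: 13 chroman-2-ol dimer
Product: 15 dimer carrying at C8 of the middle unit a (4R)-5,7-bis(benzyloxy)-4H-chromen-4-yl group, via anomeric mesylate 14 (not isolated)
Conditions: MsCl, Et3N, CH2Cl2, 0 °C → 40 °C
Reagents that add atoms: none
Why: Lactol-to-enol-ether dehydration through the anomeric sulfonate (the glycal-type elimination) proceeds under base, so the acid-labile interflavan bond is not exposed to acid and the C4 methine is not touched.

**Step 10**
Reactants: 15 4H-chromene dimer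
Product: 16 2,3-epoxide of 15, oxirane oxygen on the face opposite the C4 aryl group (used crude)
Conditions: dimethyldioxirane (acetone solution, 1.2 equiv), CH2Cl2, −78 → −20 °C; volatiles removed cold
Reagents that add atoms: dimethyldioxirane, CC1(C)OO1
Why: Dioxirane epoxidation of an enol ether under neutral conditions should occur anti to the bulky 2,6-dioxygenated aryl group at C4, fixing the C3–O bond trans to the C4 aryl bond and setting C2 and C3 together.

**Step 11**
Reactants: 17 5-bromo-1,2,3-trimethoxybenzene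
Product: 18 5-bromobenzene-1,2,3-triol
Conditions: BBr3, CH2Cl2, −78 °C → rt; H2O
Reagents that add atoms: none
Why: Lewis acid cleavage of aryl methyl ethers with BBr3 frees the pyrogallol and leaves the aryl bromide intact.

**Step 12**
Reactants: 18 5-bromobenzene-1,2,3-triol
Product: 19 5-bromo-1,2,3-tris(benzyloxy)benzene
Conditions: BnBr, K2CO3, DMF, rt, argon
Reagents that add atoms: benzyl bromide, BrCc1ccccc1
Why: Williamson benzylation of the three phenols gives the ring B precursor with the protecting groups used throughout the route.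

**Step 13**
Reactants: 19 5-bromo-1,2,3-tris(benzyloxy)benzene
Product: 21 dimethyl[3,4,5-tris(benzyloxy)phenyl]alane (solution used directly), via aryllithium 20 (not isolated)
Conditions: t-BuLi (2 equiv), Et2O–toluene, −78 °C; Me2AlCl (1.0 equiv), −78 → 0 °C
Reagents that add atoms: dimethylaluminium chloride, C[Al](C)Cl
Why: Bromine–lithium exchange followed by transmetalation of the aryllithium to the dialkylaluminium chloride is the standard entry to mixed aryl(dialkyl)alanes, which carry a single transferable aryl group per aluminium.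

**Step 14**
Reactants: 16 epoxide; 21 dimethyl[3,4,5-tris(benzyloxy)phenyl]alane (3 equiv)
Product: 22 nonadeca-O-benzyl trimer (top unit 2,3-cis-3,4-trans with free 3-OH; bottom unit 3-O-benzyl; middle unit 3-O-gallate)
Conditions: CH2Cl2–Et2O–toluene, −78 → 0 °C; aq. potassium sodium tartrate (KNaC4H4O6)
Reagents that add atoms: none
Why: Proposed new method: the Lewis acidic alane should bind the epoxide oxygen, the C2–O bond should ionise to an aryloxy-stabilised oxocarbenium ion paired with the C3 aluminate, and the sp2 aryl ligand, which migrates from aluminium in preference to methyl as alkenyl and alkynyl ligands of mixed alanes do, should then pass intramolecularly to C2 on the face of the departing oxygen, giving the 2,3-cis flavan-3-ol with C3 retained and C2 set by internal delivery; the closest known reaction type is the syn-selective opening of glycal epoxides (1,2-anhydro sugars) by aryl- and alkylalanes to 1,2-cis C-glycosides.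

**Step 15**
Reactants: 22 nonadeca-O-benzyl trimer
Product: 23 epigallocatechin-(4β→8)-epigallocatechin 3-O-gallate-(4β→8)-epigallocatechin (target)
Conditions: H2 (1 atm), Pd(OH)2/C, THF–MeOH–H2O, rt
Reagents that add atoms: none
Why: Catalytic hydrogenolysis removes all nineteen benzyl ethers under neutral conditions that are expected to leave the gallate ester, both interflavan bonds and the eight stereocentres unchanged.

**Compound list**

1 | (−)-epigallocatechin | Oc1cc(O)c2c(c1)O[C@H](c1cc(O)c(O)c(O)c1)[C@H](O)C2 | starting material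
2 | 5,7,3',4',5'-penta-O-benzyl-epigallocatechin | O[C@@H]1Cc2c(OCc5ccccc5)cc(OCc5ccccc5)cc2O[C@@H]1c6cc(OCc5ccccc5)c(OCc5ccccc5)c(OCc5ccccc5)c6 | intermediate
3 | 3,4,5-tris(benzyloxy)benzoic acid | O=C(O)c1cc(OCc2ccccc2)c(OCc2ccccc2)c(OCc2ccccc2)c1 | starting material
4 | octa-O-benzyl-epigallocatechin gallate | O=C(O[C@@H]1Cc2c(OCc5ccccc5)cc(OCc5ccccc5)cc2O[C@@H]1c6cc(OCc5ccccc5)c(OCc5ccccc5)c(OCc5ccccc5)c6)c7cc(OCc5ccccc5)c(OCc5ccccc5)c(OCc5ccccc5)c7 | intermediate
5 | 8-bromo-octa-O-benzyl-epigallocatechin gallate | O=C(O[C@@H]1Cc2c(OCc5ccccc5)cc(OCc5ccccc5)c(Br)c2O[C@@H]1c6cc(OCc5ccccc5)c(OCc5ccccc5)c(OCc5ccccc5)c6)c7cc(OCc5ccccc5)c(OCc5ccccc5)c(OCc5ccccc5)c7 | intermediate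
6 | 8-bromo-4β-(2-ethoxyethoxy)-octa-O-benzyl-epigallocatechin gallate | O=C(O[C@@H]1[C@@H](OCCOCC)c2c(OCc5ccccc5)cc(OCc5ccccc5)c(Br)c2O[C@@H]1c6cc(OCc5ccccc5)c(OCc5ccccc5)c(OCc5ccccc5)c6)c7cc(OCc5ccccc5)c(OCc5ccccc5)c(OCc5ccccc5)c7 | intermediate
7 | 3,5,7,3',4',5'-hexa-O-benzyl-epigallocatechin | c5ccccc5CO[C@@H]1Cc2c(OCc5ccccc5)cc(OCc5ccccc5)cc2O[C@@H]1c6cc(OCc5ccccc5)c(OCc5ccccc5)c(OCc5ccccc5)c6 | intermediate
8 | dimer bromide: 8-bromo-octa-O-benzyl-EGCG-(4β→8)-hexa-O-benzyl-EGC | O=C(O[C@@H]1[C@@H](c2c(OCc5ccccc5)cc(OCc5ccccc5)c3c2O[C@H](c6cc(OCc5ccccc5)c(OCc5ccccc5)c(OCc5ccccc5)c6)[C@H](OCc5ccccc5)C3)c2c(OCc5ccccc5)cc(OCc5ccccc5)c(Br)c2O[C@@H]1c6cc(OCc5ccccc5)c(OCc5ccccc5)c(OCc5ccccc5)c6)c7cc(OCc5ccccc5)c(OCc5ccccc5)c(OCc5ccccc5)c7 | intermediate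
9 | (E)-2-(3,3-diethoxyprop-1-enyl)-4,4,5,5-tetramethyl-1,3,2-dioxaborolane | CCOC(OCC)/C=C/B1OC(C)(C)C(C)(C)O1 | starting material
10 | dimer with (E)-3,3-diethoxyprop-1-enyl at C8 of the middle unit | O=C(O[C@@H]1[C@@H](c2c(OCc5ccccc5)cc(OCc5ccccc5)c3c2O[C@H](c6cc(OCc5ccccc5)c(OCc5ccccc5)c(OCc5ccccc5)c6)[C@H](OCc5ccccc5)C3)c2c(OCc5ccccc5)cc(OCc5ccccc5)c(/C=C/C(OCC)OCC)c2O[C@@H]1c6cc(OCc5ccccc5)c(OCc5ccccc5)c(OCc5ccccc5)c6)c7cc(OCc5ccccc5)c(OCc5ccccc5)c(OCc5ccccc5)c7 | intermediate
11 | dimer enal: (E)-3-oxoprop-1-enyl at C8 of the middle unit | O=C(O[C@@H]1[C@@H](c2c(OCc5ccccc5)cc(OCc5ccccc5)c3c2O[C@H](c6cc(OCc5ccccc5)c(OCc5ccccc5)c(OCc5ccccc5)c6)[C@H](OCc5ccccc5)C3)c2c(OCc5ccccc5)cc(OCc5ccccc5)c(/C=C/C=O)c2O[C@@H]1c6cc(OCc5ccccc5)c(OCc5ccccc5)c(OCc5ccccc5)c6)c7cc(OCc5ccccc5)c(OCc5ccccc5)c(OCc5ccccc5)c7 | intermediate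
12 | 3,5-bis(benzyloxy)phenol | Oc1cc(OCc5ccccc5)cc(OCc5ccccc5)c1 | starting material
13 | dimer with (4R)-5,7-bis(benzyloxy)chroman-2-ol attached through C4 to C8 of the middle unit (lactol anomers) | O=C(O[C@@H]1[C@@H](c2c(OCc5ccccc5)cc(OCc5ccccc5)c3c2O[C@H](c6cc(OCc5ccccc5)c(OCc5ccccc5)c(OCc5ccccc5)c6)[C@H](OCc5ccccc5)C3)c2c(OCc5ccccc5)cc(OCc5ccccc5)c([C@H]3c4c(OCc5ccccc5)cc(OCc5ccccc5)cc4OC(O)C3)c2O[C@@H]1c6cc(OCc5ccccc5)c(OCc5ccccc5)c(OCc5ccccc5)c6)c7cc(OCc5ccccc5)c(OCc5ccccc5)c(OCc5ccccc5)c7 | intermediate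
14 | C2 methanesulfonate of 13 | O=C(O[C@@H]1[C@@H](c2c(OCc5ccccc5)cc(OCc5ccccc5)c3c2O[C@H](c6cc(OCc5ccccc5)c(OCc5ccccc5)c(OCc5ccccc5)c6)[C@H](OCc5ccccc5)C3)c2c(OCc5ccccc5)cc(OCc5ccccc5)c([C@H]3c4c(OCc5ccccc5)cc(OCc5ccccc5)cc4OC(OS(C)(=O)=O)C3)c2O[C@@H]1c6cc(OCc5ccccc5)c(OCc5ccccc5)c(OCc5ccccc5)c6)c7cc(OCc5ccccc5)c(OCc5ccccc5)c(OCc5ccccc5)c7 | intermediate
15 | dimer with (4R)-5,7-bis(benzyloxy)-4H-chromen-4-yl at C8 of the middle unit | O=C(O[C@@H]1[C@@H](c2c(OCc5ccccc5)cc(OCc5ccccc5)c3c2O[C@H](c6cc(OCc5ccccc5)c(OCc5ccccc5)c(OCc5ccccc5)c6)[C@H](OCc5ccccc5)C3)c2c(OCc5ccccc5)cc(OCc5ccccc5)c([C@H]3c4c(OCc5ccccc5)cc(OCc5ccccc5)cc4OC=C3)c2O[C@@H]1c6cc(OCc5ccccc5)c(OCc5ccccc5)c(OCc5ccccc5)c6)c7cc(OCc5ccccc5)c(OCc5ccccc5)c(OCc5ccccc5)c7 | intermediate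
16 | 2,3-epoxide of 15, oxygen anti to the C4 aryl group | O=C(O[C@@H]1[C@@H](c2c(OCc5ccccc5)cc(OCc5ccccc5)c3c2O[C@H](c6cc(OCc5ccccc5)c(OCc5ccccc5)c(OCc5ccccc5)c6)[C@H](OCc5ccccc5)C3)c2c(OCc5ccccc5)cc(OCc5ccccc5)c([C@H]3c4c(OCc5ccccc5)cc(OCc5ccccc5)cc4O[C@H]8[C@@H]3O8)c2O[C@@H]1c6cc(OCc5ccccc5)c(OCc5ccccc5)c(OCc5ccccc5)c6)c7cc(OCc5ccccc5)c(OCc5ccccc5)c(OCc5ccccc5)c7 | intermediate
17 | 5-bromo-1,2,3-trimethoxybenzene | COc1cc(Br)cc(OC)c1OC | starting material
18 | 5-bromobenzene-1,2,3-triol | Oc1cc(Br)cc(O)c1O | intermediate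
19 | 5-bromo-1,2,3-tris(benzyloxy)benzene | Brc1cc(OCc5ccccc5)c(OCc5ccccc5)c(OCc5ccccc5)c1 | intermediate
20 | 3,4,5-tris(benzyloxy)phenyllithium | [Li]c1cc(OCc5ccccc5)c(OCc5ccccc5)c(OCc5ccccc5)c1 | intermediate
21 | dimethyl[3,4,5-tris(benzyloxy)phenyl]alane | C[Al](C)c1cc(OCc5ccccc5)c(OCc5ccccc5)c(OCc5ccccc5)c1 | intermediate
22 | nonadeca-O-benzyl trimer (top 3-OH free) | O=C(O[C@@H]1[C@@H](c2c(OCc5ccccc5)cc(OCc5ccccc5)c3c2O[C@H](c6cc(OCc5ccccc5)c(OCc5ccccc5)c(OCc5ccccc5)c6)[C@H](OCc5ccccc5)C3)c2c(OCc5ccccc5)cc(OCc5ccccc5)c([C@H]3c4c(OCc5ccccc5)cc(OCc5ccccc5)cc4O[C@H](c6cc(OCc5ccccc5)c(OCc5ccccc5)c(OCc5ccccc5)c6)[C@@H]3O)c2O[C@@H]1c6cc(OCc5ccccc5)c(OCc5ccccc5)c(OCc5ccccc5)c6)c7cc(OCc5ccccc5)c(OCc5ccccc5)c(OCc5ccccc5)c7 | intermediate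
23 | epigallocatechin-(4β→8)-epigallocatechin 3-O-gallate-(4β→8)-epigallocatechin | O=C(O[C@@H]1[C@@H](c2c(O)cc(O)c3c2O[C@H](c2cc(O)c(O)c(O)c2)[C@H](O)C3)c2c(O)cc(O)c([C@H]3c4c(O)cc(O)cc4O[C@H](c4cc(O)c(O)c(O)c4)[C@@H]3O)c2O[C@@H]1c1cc(O)c(O)c(O)c1)c1cc(O)c(O)c(O)c1 | target

**Step count and risks**

Total: 15 steps. Longest linear sequence: 11 steps from 1 (steps 1, 2, 3, 4, 6, 7, 8, 9, 10, 14, 15).

Steps most likely to fail:

1. Step 14 (bears the label). After Lewis acid ionisation of the epoxide, a 1,2-hydride shift to the chroman-3-one or proton loss may outrun the intramolecular aryl transfer. Methyl may transfer from aluminium in place of the aryl group. The labile epoxide may also decompose before the alane delivers its aryl group. Fallback, known chemistry throughout: the top unit is introduced whole by the flavan-4-yl cation coupling instead of being built on the dimer. Dimer bromide 8 is debrominated by radical reduction with tributyltin hydride and AIBN in toluene at 90 °C to the C8–H dimer F1. In parallel, penta-O-benzyl-epigallocatechin 2 is oxidised with DDQ in the presence of 2-ethoxyethanol to the 4β-(2-ethoxyethoxy) derivative F2. TMSOTf in CH2Cl2 at −78 °C then joins C4 of F2 to C8 of the upper unit of F1 (F1 in excess and recovered), trans to the C3 hydroxyl. This gives 22 directly, and the route resumes with step 15.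

2. Step 8. Iminium formation and β-attack may be slow at the di-ortho-substituted, electron-rich cinnamaldehyde. Facial selectivity may erode through mismatch with the chiral dimer, and attack through the carbon para to the phenol hydroxyl may compete. Fallback: the polarity is changed so that C3–C4 is formed on a much stronger electrophile. Enal 11 is cleaved by Lemieux–Johnson oxidation (OsO4 cat., NaIO4, 2,6-lutidine, dioxane–H2O) to the C8 carbaldehyde F3. The bromomagnesium phenoxide of 12 (from EtMgBr) adds to F3 through its ortho carbon to give the ortho-hydroxybenzhydrol F4. A weak acid (PhCO2H) then dehydrates F4 to the ortho-quinone methide, which is intercepted by the enamine formed from acetaldehyde and the diphenylprolinol silyl ether (the catalyst antipode that gives the 4R epimer to be chosen by experiment). Conjugate addition and hemiacetalisation return the route to lactol 13.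

3. Step 7. Oxidative addition and transmetalation at the hindered C8–Br bond may be slow enough that protodeboronation of 9, hydrodebromination of 8 or base-induced loss of the gallate takes over. Fallback: the three-carbon unit is built in two stages under neutral conditions. Stille coupling of 8 with tributyl(vinyl)stannane (Pd(P(t-Bu)3)2, CsF, dioxane, 80 °C) gives the C8 vinyl dimer F5. Cross-metathesis with crotonaldehyde using the second-generation Hoveyda–Grubbs catalyst, RuCl2(H2IMes)(=CH-C6H4-2-O-i-Pr), in CH2Cl2 at 40 °C then gives the E-enal 11.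

**Further compounds**

F1 | step 14 | C8–H dimer: octa-O-benzyl-EGCG-(4β→8)-hexa-O-benzyl-EGC | O=C(O[C@@H]1[C@@H](c2c(OCc5ccccc5)cc(OCc5ccccc5)c3c2O[C@H](c6cc(OCc5ccccc5)c(OCc5ccccc5)c(OCc5ccccc5)c6)[C@H](OCc5ccccc5)C3)c2c(OCc5ccccc5)cc(OCc5ccccc5)cc2O[C@@H]1c6cc(OCc5ccccc5)c(OCc5ccccc5)c(OCc5ccccc5)c6)c7cc(OCc5ccccc5)c(OCc5ccccc5)c(OCc5ccccc5)c7
F2 | step 14 | 4β-(2-ethoxyethoxy)-5,7,3',4',5'-penta-O-benzyl-epigallocatechin (3,4-trans, free 3-OH) | CCOCCO[C@H]1c2c(OCc5ccccc5)cc(OCc5ccccc5)cc2O[C@H](c6cc(OCc5ccccc5)c(OCc5ccccc5)c(OCc5ccccc5)c6)[C@@H]1O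
F3 | step 8 | dimer with a formyl group at C8 of the middle unit | O=C(O[C@@H]1[C@@H](c2c(OCc5ccccc5)cc(OCc5ccccc5)c3c2O[C@H](c6cc(OCc5ccccc5)c(OCc5ccccc5)c(OCc5ccccc5)c6)[C@H](OCc5ccccc5)C3)c2c(OCc5ccccc5)cc(OCc5ccccc5)c(C=O)c2O[C@@H]1c6cc(OCc5ccccc5)c(OCc5ccccc5)c(OCc5ccccc5)c6)c7cc(OCc5ccccc5)c(OCc5ccccc5)c(OCc5ccccc5)c7
F4 | step 8 | dimer with a [2-hydroxy-4,6-bis(benzyloxy)phenyl](hydroxy)methyl group at C8 of the middle unit (carbinol epimers) | O=C(O[C@@H]1[C@@H](c2c(OCc5ccccc5)cc(OCc5ccccc5)c3c2O[C@H](c6cc(OCc5ccccc5)c(OCc5ccccc5)c(OCc5ccccc5)c6)[C@H](OCc5ccccc5)C3)c2c(OCc5ccccc5)cc(OCc5ccccc5)c(C(O)c8c(O)cc(OCc5ccccc5)cc8OCc5ccccc5)c2O[C@@H]1c6cc(OCc5ccccc5)c(OCc5ccccc5)c(OCc5ccccc5)c6)c7cc(OCc5ccccc5)c(OCc5ccccc5)c(OCc5ccccc5)c7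
F5 | step 7 | dimer with a vinyl group at C8 of the middle unit | O=C(O[C@@H]1[C@@H](c2c(OCc5ccccc5)cc(OCc5ccccc5)c3c2O[C@H](c6cc(OCc5ccccc5)c(OCc5ccccc5)c(OCc5ccccc5)c6)[C@H](OCc5ccccc5)C3)c2c(OCc5ccccc5)cc(OCc5ccccc5)c(C=C)c2O[C@@H]1c6cc(OCc5ccccc5)c(OCc5ccccc5)c(OCc5ccccc5)c6)c7cc(OCc5ccccc5)c(OCc5ccccc5)c(OCc5ccccc5)c7
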